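**Strategy.** The dihydrobenzofuran is disconnected at C2–C3. C3 is attached to C3a of ring A and carries a carbon at the ester level (the later CH2OH), so it can serve as a donor/acceptor carbene carbon, while C2 is the O-benzylic CH2 of an aryl benzyl ether. A chiral dirhodium tetracarboxylate therefore closes the five-membered ring by diastereoselective 1,5 C–H insertion of an ortho-(benzyloxy)aryl diazoacetate, setting C2; base equilibration then sets C3 trans. The precursor already carries the aldehyde as a dioxolane and the syringyl oxygen as an aryloxyacetyl oxazolidinone, which afterwards delivers the erythro arylglycerol unit by an anti-aldol reaction and a final global reduction–hydrolysis.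

Key step: step 5

Assumption (remark on the chemistry): Rh2(S-PTTL)4 (dirhodium tetrakis[N-phthaloyl-(S)-tert-leucinate]) is taken to select the benzylic hydrogen that leads to the (2R) centre, by analogy with simpler 2-(benzyloxy)aryl diazoacetates; the mirror-image catalyst Rh2(R-PTTL)4 would be used if the sense proved opposite.

Assumption (remark on the chemistry): the MgCl2-catalysed anti-aldol of the N-acyl oxazolidinone is taken to proceed through the magnesium-chelated Z-enolate with attack on the face away from the 4-benzyl group, which for the (R)-auxiliary gives the (7S,8R) erythro unit.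

**Step 1**
Reactants: 1 4-(hydroxymethyl)-2,6-dimethoxyphenol (syringyl alcohol); 2 (R)-4-benzyl-3-(chloroacetyl)oxazolidin-2-one
Product: 3 (R)-4-benzyl-3-{[4-(hydroxymethyl)-2,6-dimethoxyphenoxy]acetyl}oxazolidin-2-one
Conditions: K2CO3, NaI (cat.), MeCN, 40 °C
Reagents that add atoms: none
Why: Williamson etherification: the phenoxide of 1, much more acidic than its benzylic alcohol, displaces halide (chloride exchanged for iodide in the flask, Finkelstein) from the α-halo imide by SN2 under mild carbonate conditions that should leave the N-acyl oxazolidinone intact, so that the auxiliary-bearing glycolate also protects the syringyl oxygen; no stereocentre is formed.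

**Step 2**
Reactants: 3 the benzylic alcohol from step 1; 4 4-hydroxy-3-iodo-5-methoxybenzaldehyde (5-iodovanillin)
Product: 5 (R)-4-benzyl-3-({4-[(4-formyl-2-iodo-6-methoxyphenoxy)methyl]-2,6-dimethoxyphenoxy}acetyl)oxazolidin-2-one
Conditions: PPh3, DIAD, THF, 0 °C → rt
Reagents that add atoms: none
Why: Mitsunobu reaction: the acidic phenol 4 is alkylated by the alkoxyphosphonium ion of the primary benzylic alcohol of 3 under neutral conditions tolerated by the aldehyde, the aryl iodide and the imide; no stereocentre is formed.

**Step 3**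
Reactants: 5 the aryl benzyl ether aldehyde
Product: 6 the 1,3-dioxolane of 5
Conditions: TMSOCH2CH2OTMS, TMSOTf (cat.), CH2Cl2, −78 → −20 °C; pyridine quench
Reagents that add atoms: 1,2-bis(trimethylsilyloxy)ethane, C[Si](C)(C)OCCO[Si](C)(C)C
Why: Aprotic acetalisation with the bis-silyl ether of ethylene glycol under silyl triflate catalysis at low temperature masks the aldehyde, which would otherwise compete as an electrophile in step 6 and be reduced in step 7, without touching the benzylic aryl ether or the imide.

**Step 4**
Reactants: 6 the aryl iodide; 7 ethyl diazoacetate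
Product: 8 ethyl 2-diazo-2-arylacetate (aryl = ring A carrying the syringyl-type benzyloxy group ortho, OMe, and the dioxolane)
Conditions: Pd(PPh3)4 (5 mol %), Ag2CO3 (0.5 equiv), Et3N, toluene, rt, dark
Reagents that add atoms: none
Why: Pd-catalysed cross-coupling of an aryl iodide with the C–H bond of an acceptor diazo ester (oxidative addition at zerovalent palladium, silver/amine-assisted metalation of the diazo carbon, reductive elimination at room temperature before N2 is lost) should install the aryldiazoacetate directly and leave the less acidic imide methylene alone.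

**Step 5**
Reactants: 8 the aryl diazoacetate
Product: 10 ethyl (2R,3R)-trans-2-aryl-5-(1,3-dioxolan-2-yl)-7-methoxy-2,3-dihydrobenzofuran-3-carboxylate, via cis-dihydrobenzofuran ester 9 (not isolated)
Conditions: Rh2(S-PTTL)4 (2 mol %), toluene, −60 → −40 °C, slow addition of 8; then DBU, rt → 40 °C
Reagents that add atoms: none
Why: Loss of N2 from 8 at the dirhodium centre (divalent rhodium) gives a donor/acceptor carbenoid whose carbon inserts into one of the two diastereotopic O-benzylic C–H bonds in 1,5 relationship through a concerted, asynchronous three-centre transition state (hydride-like transfer to the carbenoid carbon with C–C bond formation), which creates the C2–C3 bond and the dihydrofuran ring in one event. The closest known reaction type is the enantioselective intramolecular C–H insertion of 2-(benzyloxy)aryl diazoacetates with chiral dirhodium tetracarboxylates to cis-2-aryl-2,3-dihydrobenzofuran-3-carboxylates. The ring closes in the 1,5-insertion mode (five-membered ring, both bond-forming carbons in the ring), attack on the ether oxygen being excluded because the oxonium ylide would be four-membered. C2 is set by the chiral carboxylate pocket of the catalyst (choice between the diastereotopic hydrogens); C3 is formed cis under kinetic control and is then equilibrated by DBU through the ester enolate to the more stable trans ester, C2 staying untouched because ring opening from that enolate would be the reverse of a 5-endo-trig closure. The step needs chemoselectivity for this C–H bond over carbene dimerisation, aromatic cycloaddition and reaction at the remote imide or acetal, which is secured by the 1,5 relationship, the activation of the C–H bond by the ether oxygen and the electron-rich syringyl ring, low temperature and slow addition.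

**Step 6**
Reactants: 10 the trans ester imide; 11 4-formyl-2-methoxyphenyl acetate (vanillin acetate)
Product: 12 anti-aldol adduct as its trimethylsilyl ether, (2S,3S) in the acyl chain
Conditions: MgCl2 (20 mol %), Et3N, TMSCl, EtOAc, rt; non-acidic work-up
Reagents that add atoms: chlorotrimethylsilane, C[Si](C)(C)Cl
Why: MgCl2-catalysed direct anti-aldol reaction of an N-acyl oxazolidinone with a non-enolisable aromatic aldehyde: soft enolisation gives the chelated Z-enolate, which should add to 11 on the face away from the 4-benzyl group through a boat-like transition state to the anti adduct, silylation releasing magnesium; this sets the carbinol centre (S) and the aryloxy-bearing centre (S in the imide, R after reduction), i.e. the erythro relationship.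

**Step 7**
Reactants: 12 the silylated aldol adduct
Product: 14 the target, via silylated acetal triol 13 (not isolated)
Conditions: LiBH4, MeOH (2 equiv), THF, 0 °C → rt; then 1 M aq. HCl to pH 2, THF, 0 °C → rt
Reagents that add atoms: water, O
Why: LiBH4 should cleave the imide reductively to the primary alcohol with release of the auxiliary, reduce the ethyl ester to the hydroxymethyl group and remove the phenolic acetate, and the acidic work-up then hydrolyses the dioxolane to the aldehyde (only after all hydride is destroyed) and the silyl ether by Si–O cleavage, so that no stereocentre is touched.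

**Compound list**

1 | 4-(hydroxymethyl)-2,6-dimethoxyphenol | COc1cc(CO)cc(OC)c1O | starting material
2 | (R)-4-benzyl-3-(chloroacetyl)oxazolidin-2-one | O=C(CCl)N1[C@H](Cc2ccccc2)COC1=O | starting material
3 | (R)-4-benzyl-3-{[4-(hydroxymethyl)-2,6-dimethoxyphenoxy]acetyl}oxazolidin-2-one | O=C(COc1c(OC)cc(CO)cc1OC)N1[C@H](Cc2ccccc2)COC1=O | intermediate
4 | 4-hydroxy-3-iodo-5-methoxybenzaldehyde | COc1cc(C=O)cc(I)c1O | starting material
5 | (R)-4-benzyl-3-({4-[(4-formyl-2-iodo-6-methoxyphenoxy)methyl]-2,6-dimethoxyphenoxy}acetyl)oxazolidin-2-one | O=C(COc1c(OC)cc(COc2c(I)cc(C=O)cc2OC)cc1OC)N1[C@H](Cc2ccccc2)COC1=O | intermediate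
6 | (R)-4-benzyl-3-[(4-{[4-(1,3-dioxolan-2-yl)-2-iodo-6-methoxyphenoxy]methyl}-2,6-dimethoxyphenoxy)acetyl]oxazolidin-2-one | O=C(COc1c(OC)cc(COc2c(I)cc(C3OCCO3)cc2OC)cc1OC)N1[C@H](Cc2ccccc2)COC1=O | intermediate
7 | ethyl diazoacetate | CCOC(=O)C=[N+]=[N-] | starting material
8 | ethyl 2-diazo-2-{2-[(4-{2-[(R)-4-benzyl-2-oxooxazolidin-3-yl]-2-oxoethoxy}-3,5-dimethoxybenzyl)oxy]-5-(1,3-dioxolan-2-yl)-3-methoxyphenyl}acetate | CCOC(=O)C(=[N+]=[N-])c1cc(C2OCCO2)cc(OC)c1OCc1cc(OC)c(OCC(=O)N2[C@H](Cc3ccccc3)COC2=O)c(OC)c1 | intermediate
9 | ethyl (2R,3S)-cis-2-(4-{2-[(R)-4-benzyl-2-oxooxazolidin-3-yl]-2-oxoethoxy}-3,5-dimethoxyphenyl)-5-(1,3-dioxolan-2-yl)-7-methoxy-2,3-dihydrobenzofuran-3-carboxylate | O=C(COc1c(OC)cc([C@@H]2Oc3c(OC)cc(C4OCCO4)cc3[C@@H]2C(=O)OCC)cc1OC)N1[C@H](Cc2ccccc2)COC1=O | intermediate (not isolated)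
10 | ethyl (2R,3R)-trans-2-(4-{2-[(R)-4-benzyl-2-oxooxazolidin-3-yl]-2-oxoethoxy}-3,5-dimethoxyphenyl)-5-(1,3-dioxolan-2-yl)-7-methoxy-2,3-dihydrobenzofuran-3-carboxylate | O=C(COc1c(OC)cc([C@@H]2Oc3c(OC)cc(C4OCCO4)cc3[C@H]2C(=O)OCC)cc1OC)N1[C@H](Cc2ccccc2)COC1=O | intermediate
11 | 4-formyl-2-methoxyphenyl acetate | CC(=O)Oc1ccc(C=O)cc1OC | starting material
12 | ethyl (2R,3R)-2-(4-{[(1S,2S)-1-(4-acetoxy-3-methoxyphenyl)-3-[(R)-4-benzyl-2-oxooxazolidin-3-yl]-3-oxo-1-(trimethylsilyloxy)propan-2-yl]oxy}-3,5-dimethoxyphenyl)-5-(1,3-dioxolan-2-yl)-7-methoxy-2,3-dihydrobenzofuran-3-carboxylate | CC(=O)Oc1ccc([C@H](O[Si](C)(C)C)[C@@H](C(=O)N2[C@H](Cc3ccccc3)COC2=O)Oc2c(OC)cc([C@@H]3Oc4c(OC)cc(C5OCCO5)cc4[C@H]3C(=O)OCC)cc2OC)cc1OC | intermediate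
13 | (2R)-2-{4-[(2R,3S)-5-(1,3-dioxolan-2-yl)-3-(hydroxymethyl)-7-methoxy-2,3-dihydrobenzofuran-2-yl]-2,6-dimethoxyphenoxy}-3-(4-hydroxy-3-methoxyphenyl)-3-(S)-(trimethylsilyloxy)propan-1-ol | COc1cc([C@H](O[Si](C)(C)C)[C@@H](CO)Oc2c(OC)cc([C@@H]3Oc4c(OC)cc(C5OCCO5)cc4[C@H]3CO)cc2OC)ccc1O | intermediate (not isolated)
14 | (2R,3S)-2-(4-{[(1S,2R)-1,3-dihydroxy-1-(4-hydroxy-3-methoxyphenyl)propan-2-yl]oxy}-3,5-dimethoxyphenyl)-3-(hydroxymethyl)-7-methoxy-2,3-dihydrobenzofuran-5-carbaldehyde | COc1cc([C@H](O)[C@@H](CO)Oc2c(OC)cc([C@@H]3Oc4c(OC)cc(C=O)cc4[C@H]3CO)cc2OC)ccc1O | target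

**Totals.** Total step count: 7. Longest linear sequence: 7 steps (from 1 and 2 to 14; compounds 4, 7 and 11 enter as commercial partners).

**Steps most likely to fail**

1. Step 5 (key step). What may go wrong: poor discrimination between the two diastereotopic benzylic hydrogens on this doubly ortho-substituted aryl ether, inhibition of the catalyst by the imide carbonyl groups, or slow base equilibration of the ester with competing ring opening. Fallback (stereocontrol by a covalently bound ester auxiliary matched to a chiral catalyst, expected to give the trans ester directly): it sets out from 6. One enantiomer of ethyl lactate is heated with pyrrolidine to give 2-hydroxy-1-(pyrrolidin-1-yl)propan-1-one F1, which is acylated with succinimidyl diazoacetate (Et3N, CH2Cl2) to 1-oxo-1-(pyrrolidin-1-yl)propan-2-yl diazoacetate F2. Coupling of F2 with 6 under the conditions of step 4 should give the lactamide aryldiazoacetate F3. Rh2(DOSP)4 (dirhodium tetrakis[N-(4-dodecylphenylsulfonyl)prolinate]) in CH2Cl2 should then give the trans-(2R,3R) lactamide ester F4 by double stereodifferentiation; the lactamide and catalyst enantiomers are chosen as the matched pair that delivers 2R, and DBU equilibration is added only if cis ester remains. The anti-aldol of step 6 with 11 converts F4 into the silylated adduct F5. Under the conditions of step 7 the lactamide ester is reduced as the ethyl ester was, which brings the sequence back to the route at 13 and hence 14.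

2. Step 6. What may go wrong: erosion of anti selectivity or of facial control because the 2,6-dimethoxyaryloxy group competes for magnesium, or incomplete silylative turnover. Fallback (stoichiometric boron enolate and external Lewis acid activation through an open transition state): it sets out from 10. Enolisation with Bu2BOTf and iPr2NEt (CH2Cl2, −78 → 0 °C) and addition of the dibutylboron enolate at −78 °C to 11 precomplexed with Et2AlCl should give the free anti-aldol, the (2S,3S)-β-hydroxy imide F6, with the same sense at both centres. Silylation (TMSCl, imidazole, CH2Cl2) comes back to the route at 12.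

3. Step 4. What may go wrong: sluggish coupling at the ortho-alkoxylated iodide and loss of the diazo group through carbene formation at palladium. Fallback (carbon framework first, diazo group second): it sets out from 6. Pd-catalysed arylation of the Reformatsky reagent BrZnCH2CO2Et (Pd2(dba)3, P(t-Bu)3, THF, rt → 60 °C) should give the ethyl arylacetate F7. Regitz diazo transfer with 4-acetamidobenzenesulfonyl azide and DBU (MeCN, 0 °C), which is expected to act only at the benzylic ester methylene, comes back to the route at 8.

**Further compounds**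

F1 | step 5 | 2-hydroxy-1-(pyrrolidin-1-yl)propan-1-one (one enantiomer; lactamide stereocentre left unspecified in the SMILES of F1–F5) | CC(O)C(=O)N1CCCC1
F2 | step 5 | 1-oxo-1-(pyrrolidin-1-yl)propan-2-yl diazoacetate | [N-]=[N+]=CC(=O)OC(C)C(=O)N1CCCC1
F3 | step 5 | 1-oxo-1-(pyrrolidin-1-yl)propan-2-yl 2-diazo-2-{2-[(4-{2-[(R)-4-benzyl-2-oxooxazolidin-3-yl]-2-oxoethoxy}-3,5-dimethoxybenzyl)oxy]-5-(1,3-dioxolan-2-yl)-3-methoxyphenyl}acetate | CC(OC(=O)C(=[N+]=[N-])c1cc(C2OCCO2)cc(OC)c1OCc1cc(OC)c(OCC(=O)N2[C@H](Cc3ccccc3)COC2=O)c(OC)c1)C(=O)N1CCCC1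
F4 | step 5 | 1-oxo-1-(pyrrolidin-1-yl)propan-2-yl (2R,3R)-trans-2-(4-{2-[(R)-4-benzyl-2-oxooxazolidin-3-yl]-2-oxoethoxy}-3,5-dimethoxyphenyl)-5-(1,3-dioxolan-2-yl)-7-methoxy-2,3-dihydrobenzofuran-3-carboxylate | O=C(COc1c(OC)cc([C@@H]2Oc3c(OC)cc(C4OCCO4)cc3[C@H]2C(=O)OC(C)C(=O)N2CCCC2)cc1OC)N1[C@H](Cc2ccccc2)COC1=O
F5 | step 5 | lactamide-ester analogue of 12 (silylated (2S,3S) anti-aldol adduct of F4 with 11) | CC(=O)Oc1ccc([C@H](O[Si](C)(C)C)[C@@H](C(=O)N2[C@H](Cc3ccccc3)COC2=O)Oc2c(OC)cc([C@@H]3Oc4c(OC)cc(C5OCCO5)cc4[C@H]3C(=O)OC(C)C(=O)N3CCCC3)cc2OC)cc1OC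
F6 | step 6 | free (2S,3S) anti-aldol adduct (12 without the trimethylsilyl group) | CC(=O)Oc1ccc([C@H](O)[C@@H](C(=O)N2[C@H](Cc3ccccc3)COC2=O)Oc2c(OC)cc([C@@H]3Oc4c(OC)cc(C5OCCO5)cc4[C@H]3C(=O)OCC)cc2OC)cc1OC
F7 | step 4 | ethyl 2-{2-[(4-{2-[(R)-4-benzyl-2-oxooxazolidin-3-yl]-2-oxoethoxy}-3,5-dimethoxybenzyl)oxy]-5-(1,3-dioxolan-2-yl)-3-methoxyphenyl}acetate | CCOC(=O)Cc1cc(C2OCCO2)cc(OC)c1OCc1cc(OC)c(OCC(=O)N2[C@H](Cc3ccccc3)COC2=O)c(OC)c1
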